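The constants are made up; the run is a simulation.

Time in this flask is best counted in turnovers, and the count is reckoned here in fractions of the charge.

substrate 0.010 M; reagent in the second phase 9.50 mM; time 3.0 h; volume of the second phase over the first 0.50

    reagent in the reaction phase ⇌ reagent in the second phase, rate k1*([reagent in the reaction phase] - [reagent in the second phase]/K1) per volume of the first phase (K1 = 0.88, k1 = 1.72 min⁻¹)
    substrate + reagent in the reaction phase → target (k2 = 2.41 L mol⁻¹ min⁻¹)
    reagent in the reaction phase + target → over-reacted product (k3 = 1.10 L mol⁻¹ min⁻¹)
    substrate + target → side product (k4 = 0.804 L mol⁻¹ min⁻¹)

- how much target there is at 3.0 h, in percent of the substrate charged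
- part of the substrate charged that has reacted at 3.0 h

- percent here means substrate units held: one side product counts as two
- in the second phase: reagent in the second phase; everything else is in the first
- charges count per volume of the first phase; a concentration in a rate is the amount of a species over the volume of its own phase; every rate counts per litre of the first phase
- run time (flask): 3.0 h

The crossing, at 1.72 min⁻¹, is far quicker than step 2, whose substrate-side rate is 0.0241 min⁻¹. The reagent therefore stands at its partition, with share f in the reaction phase. At charged levels over the run, substrate makes N turnovers to target and target makes n turnovers to side product:

f = 0.694

N = 2.86

n = 1.45

Twice n over N gives one number, S: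

S = 1.01

S is the side-path number, the substrate units entering side product per unit entering target, with target and reagent at charged levels.

Reagent is charged at 0.950 of the substrate, so my estimate counts a second-order fall over N plus n turnovers, which puts the reacted part at 81.2%. Dividing that part by one plus S gives target of 40.4%.

One number is not enough, though. Over-reaction gives target 1.31 turnovers, close to n, and S omits them; adding their 0.456 units per unit of target to the divisor lowers my target to 32.9%.

The forecast gives 29% of target and 78% reacted, having “treated the reagent as partitioned at equilibrium”; its target is lower than mine.

The flask gives 32.1% of target and 80.1% reacted, so the forecast stands: a third of the substrate charged is target at 3.0 h. Beside it this flask holds 33.5% as side product, which is 1.04 parts per part of target, read against S of 1.01. The neighbour charged with 0.0060 M of substrate has S of 0.607 and holds 21.0% of side product against 39.7% of target, or 0.529 parts per part.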